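At the last readings, 10.0 h in the violet run and 10.0 h in the blue run, target plus isomer of the product stood at 29.1% and 45.4%, close to the partner charged over the substrate charged, 30.0% and 44.0%.

the same everywhere: substrate 0.050 M
- violet: partner 0.015 M; run made earlier
- blue: partner 0.022 M; run made earlier
- flask: partner 0.0300 M; time 12 h

| run | time / h | substrate / % | target / % | isomer of the product / % |
|---|---|---|---|---|
| violet | 1.33 | 35.4 | 25.0 | 2.7 |
| violet | 3.00 | 34.9 | 24.7 | 8.1 |
| violet | 4.00 | 34.7 | 21.2 | 7.0 |
| violet | 6.00 | 35.4 | 21.0 | 9.9 |
| violet | 8.00 | 33.8 | 18.8 | 10.3 |
| violet | 10.0 | 34.6 | 17.2 | 11.9 |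
| blue | 0.500 | 30.7 | 39.2 | 0.1 |
| blue | 1.33 | 31.5 | 38.7 | 5.5 |
| blue | 2.50 | 31.0 | 35.0 | 10.3 |
| blue | 4.00 | 29.1 | 32.6 | 12.4 |
| blue | 6.00 | 29.3 | 28.0 | 12.7 |
| blue | 8.00 | 29.2 | 27.0 | 14.2 |
| blue | 10.0 | 30.4 | 27.7 | 17.7 |

(scatter of a reading: 1 percentage point)

- the numbers in the tables scatter with a standard deviation of 1 percentage point
- a reading or a percentage of substrate is of its free form alone

1. where most of what was charged as substrate, at 12 h is found (substrate / isomer of the product / target)
2. the largest share itself, whichever of these holds it, in percent of the substrate charged

So I took partner as the limiting reagent and reckoned this flask's pool, target plus isomer of the product together, as 60.0%, the partner charged over the substrate charged. How much of the pool stays target? At the last blue reading target held 0.610 of the sum, so I expected 36.6% target and 23.4% isomer of the product in this flask at 12 h. Could free substrate stand higher than target? At the last readings it stood at 34.6% in the violet run and 30.4% in the blue run, lower with more partner, so I put it below the blue reading and thus below my target figure. The forecast, lower than my figure, gave target at 34%, holding that “partner is limiting and consumed quickly”.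

The flask gave target at 37.7%, with isomer of the product at 22.3% and substrate at 23.7%; target plus isomer came to 60.0%, the pool.

    substrate + partner → target (k = 0.0930 M⁻¹ s⁻¹)
    target ⇌ isomer of the product (K = 0.610, k = 3.60 × 10⁻⁵ s⁻¹)
    2 substrate ⇌ resting dimer, settled at all times (K = 29.0 M⁻¹)

The half-life of substrate by its conversion with partner, at the charges, was 0.069 h, against 5.3 h for the forward step from target to isomer. By 1.20 h the flask had 99.6% of its conversion into target behind it, with isomer at 6.67%. For the neighbour charged with 0.20 M of substrate, the pool reckons to 15.0%, which with the same split gives 9.15% target. That neighbour held 9.41% target and 5.59% isomer at the asked time, and there free substrate at 23.1% stood above target.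

(The data stem from a simulated flask on assumed constants; noise was put on by code.)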